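**Retrosynthetic overview**
1. The strategy rests on C3 of the furan-2,4(3H,5H)-dione ring, a quaternary carbon held between the lactone carbonyl C2 and the ketone C4. C2–C3 with its aryl and prenyl groups maps onto an aryl(prenyl)ketene. O1–C5(=CHAr)–C4 maps onto the ring oxygen, C5 and the acyl carbon of a (Z)-5-arylidene-2,2-dimethyl-1,3-dioxolan-4-one.
2. Key disconnections: C3–C4 and O1–C2, both made in one chiral-Lewis-base-catalysed formal (3+2) annulation with loss of acetone. Only the removal of two aryl TIPS ethers follows.
3. The dioxolanone partner comes from a Wittig olefination of 3-prenyl-4-silyloxybenzaldehyde with the phosphonium salt of glycolic acid acetonide. The ketene partner comes from α-prenylation of a methyl arylacetate, saponification, neutral acid chloride formation and dehydrochlorination.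
4. Both aryl prenyl groups come from linear-selective Suzuki–Miyaura coupling of prenylboronic acid pinacol ester with ortho-bromo TIPS ethers. The aldehyde is masked as its dimethyl acetal during the coupling, because allylboronates add to free aldehydes.
5. Ring order: both arenes are bought, and the dioxolanone ring is bought and sacrificed. The furandione is the only ring built, and it is closed in the key step.

Key step: step 14

Assumption: the sense of induction of the planar-chiral catalyst in step 14 cannot be predicted. The (−)-antipode is written, and the (+)-antipode would be used instead if the configurational assignment of the first sample of 21 points to (R). Abbreviations: prenyl = 3-methylbut-2-en-1-yl, TIPS = triisopropylsilyl.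

**Step 1**
Reactants: 1 3-bromo-4-hydroxybenzaldehyde
Product: 2 3-bromo-4-(triisopropylsilyloxy)benzaldehyde
Conditions: TIPSCl (1.2 equiv), imidazole (2.5 equiv), DMF, rt
Reagents that add atoms: triisopropylsilyl chloride, CC(C)[Si](Cl)(C(C)C)C(C)C
Why: Imidazole-promoted O-silylation of an acidic phenol leaves the aldehyde untouched, and the bulky silyl ether later keeps the phenol away from the ketene and prevents chroman formation.

**Step 2**
Reactants: 2 3-bromo-4-(triisopropylsilyloxy)benzaldehyde
Product: 3 3-bromo-4-(triisopropylsilyloxy)benzaldehyde dimethyl acetal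
Conditions: HC(OMe)3 (3 equiv), p-TsOH·H2O (1 mol %), MeOH, rt; Et3N quench
Reagents that add atoms: trimethyl orthoformate, COC(OC)OC; methanol, CO
Why: Acid-catalysed acetalisation driven by the orthoformate masks the aldehyde, which would otherwise undergo allylboration by 4 in the next step, and it also removes the para acceptor that makes the aryl silyl ether labile to aqueous base.

**Step 3**
Reactants: 3 3-bromo-4-(triisopropylsilyloxy)benzaldehyde dimethyl acetal; 4 prenylboronic acid pinacol ester
Product: 5 3-prenyl-4-(triisopropylsilyloxy)benzaldehyde dimethyl acetal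
Conditions: 4 (1.5 equiv), Pd-PEPPSI-IPent (3 mol %), K3PO4 (3 equiv), THF/H2O, 60 °C; filtration through Et3N-deactivated silica to strip boron residues
Reagents that add atoms: none
Why: In this Suzuki–Miyaura allyl–aryl coupling the very bulky ligand lets the σ-allylpalladium formed on transmetalation settle as the primary isomer before reductive elimination, so the linear prenyl arene should form rather than the 1,1-dimethylallyl isomer.

**Step 4**
Reactants: 5 3-prenyl-4-(triisopropylsilyloxy)benzaldehyde dimethyl acetal
Product: 6 3-prenyl-4-(triisopropylsilyloxy)benzaldehyde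
Conditions: 1 M aq HCl (cat.), THF/H2O, 0 °C to rt
Reagents that add atoms: water, O
Why: Acetal hydrolysis of an electron-rich benzylic acetal needs only dilute acid, which spares the trisubstituted alkene and the aryl TIPS ether, and no allylboronate is left to attack the liberated aldehyde.

**Step 5**
Reactants: 7 2,2-dimethyl-1,3-dioxolan-4-one
Product: 8 (±)-5-bromo-2,2-dimethyl-1,3-dioxolan-4-one
Conditions: NBS (1.05 equiv), AIBN (2 mol %), PhCF3, 85 °C; succinimide filtered off, product used crude
Reagents that add atoms: N-bromosuccinimide, O=C1CCC(=O)N1Br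
Why: Wohl–Ziegler radical bromination selects C5–H because the radical there is captodatively stabilised by the ring oxygen and the carbonyl group, while the ketal methyl groups are unactivated.

**Step 6**
Reactants: 8 (±)-5-bromo-2,2-dimethyl-1,3-dioxolan-4-one
Product: 9 (±)-(2,2-dimethyl-5-oxo-1,3-dioxolan-4-yl)triphenylphosphonium bromide
Conditions: PPh3 (1.0 equiv), toluene, rt; salt collected by filtration under N2
Reagents that add atoms: triphenylphosphine, c1ccc(cc1)P(c1ccccc1)c1ccccc1
Why: The α-alkoxy-α-bromo ester is a highly reactive alkylating agent, so quaternisation of the phosphine is fast, and precipitation of the salt removes it from further reaction.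

**Step 7**
Reactants: 9 (±)-(2,2-dimethyl-5-oxo-1,3-dioxolan-4-yl)triphenylphosphonium bromide; 6 3-prenyl-4-(triisopropylsilyloxy)benzaldehyde
Product: 11 (Z)-2,2-dimethyl-5-[3-prenyl-4-(triisopropylsilyloxy)benzylidene]-1,3-dioxolan-4-one, via dioxolanone ylide 10 (not isolated)
Conditions: DABCO (1.1 equiv), toluene, rt, 30 min; then 6, 80 °C; chromatography to remove any E isomer
Reagents that add atoms: none
Why: Wittig olefination with a carbonyl-stabilised ylide places the aryl group trans to the lactone carbonyl, that is cis to the ring oxygen (Z), and this is also the less crowded alkene.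

**Step 8**
Reactants: 12 methyl 2-(3-bromo-4-hydroxyphenyl)acetate
Product: 13 methyl 2-[3-bromo-4-(triisopropylsilyloxy)phenyl]acetate
Conditions: TIPSCl (1.2 equiv), imidazole (2.5 equiv), DMF, rt
Reagents that add atoms: triisopropylsilyl chloride, CC(C)[Si](Cl)(C(C)C)C(C)C
Why: This is the same imidazole-promoted O-silylation as in step 1, and the methyl ester is inert under these conditions.

**Step 9**
Reactants: 13 methyl 2-[3-bromo-4-(triisopropylsilyloxy)phenyl]acetate; 4 prenylboronic acid pinacol ester
Product: 14 methyl 2-[3-prenyl-4-(triisopropylsilyloxy)phenyl]acetate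
Conditions: 4 (1.5 equiv), Pd-PEPPSI-IPent (3 mol %), K3PO4 (3 equiv), THF/H2O, 60 °C
Reagents that add atoms: none
Why: The linear-selective Suzuki–Miyaura prenylation of step 3 is repeated, with phosphate instead of hydroxide as the base so that the methyl ester and the aryl silyl ether should persist.

**Step 10**
Reactants: 14 methyl 2-[3-prenyl-4-(triisopropylsilyloxy)phenyl]acetate; 15 prenyl bromide
Product: 17 methyl (±)-5-methyl-2-[3-prenyl-4-(triisopropylsilyloxy)phenyl]hex-4-enoate, via lithium enolate 16 (not isolated)
Conditions: LDA (1.05 equiv), THF, −78 °C; then 15 (1.1 equiv), −78 to −20 °C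
Reagents that add atoms: none
Why: Ester enolate alkylation by SN2 attack on a reactive primary allylic bromide should stop at monoalkylation with one equivalent of base, and the new stereocentre is racemic, which does not matter because it is erased in step 13.

**Step 11**
Reactants: 17 methyl (±)-5-methyl-2-[3-prenyl-4-(triisopropylsilyloxy)phenyl]hex-4-enoate
Product: 18 (±)-5-methyl-2-[3-prenyl-4-(triisopropylsilyloxy)phenyl]hex-4-enoic acid
Conditions: LiOH·H2O (3 equiv), THF/MeOH/H2O, rt; then cold 0.5 M HCl to pH 3–4
Reagents that add atoms: lithium hydroxide, [Li+].[OH-]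
Why: Saponification of the methyl ester at room temperature should be faster than attack on the aryl TIPS ether, which has no para acceptor and is shielded by three isopropyl groups and the ortho prenyl chain.

**Step 12**
Reactants: 18 (±)-5-methyl-2-[3-prenyl-4-(triisopropylsilyloxy)phenyl]hex-4-enoic acid
Product: 19 (±)-5-methyl-2-[3-prenyl-4-(triisopropylsilyloxy)phenyl]hex-4-enoyl chloride
Conditions: 1-chloro-N,N,2-trimethylpropenylamine (1.1 equiv), CH2Cl2, 0 °C to rt; amide by-product and volatiles removed under high vacuum
Reagents that add atoms: 1-chloro-N,N,2-trimethylprop-1-en-1-amine, CC(C)=C(Cl)N(C)C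
Why: Acid chloride formation with an α-chloroenamine runs through an acyloxyiminium chloride and releases a neutral amide instead of HCl, so the two trisubstituted alkenes are not hydrochlorinated.

**Step 13**
Reactants: 19 (±)-5-methyl-2-[3-prenyl-4-(triisopropylsilyloxy)phenyl]hex-4-enoyl chloride
Product: 20 prenyl[3-prenyl-4-(triisopropylsilyloxy)phenyl]ketene, kept as a toluene stock solution
Conditions: Me2NEt (1.5 equiv), Et2O, 0 °C to rt, Ar; filtration under Ar, evaporation (removes the volatile excess amine), redissolved in toluene, titre checked by IR/NMR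
Reagents that add atoms: none
Why: Amine-mediated dehydrochlorination of an α-aryl-α-alkyl acid chloride is the standard entry to aryl(alkyl)ketenes, which are stabilised by aryl conjugation and substitution, and the racemic α-carbon becomes planar.

**Step 14**
Reactants: 11 (Z)-2,2-dimethyl-5-[3-prenyl-4-(triisopropylsilyloxy)benzylidene]-1,3-dioxolan-4-one; 20 prenyl[3-prenyl-4-(triisopropylsilyloxy)phenyl]ketene
Product: 21 (3S,5Z)-3-prenyl-3-[3-prenyl-4-(triisopropylsilyloxy)phenyl]-5-[3-prenyl-4-(triisopropylsilyloxy)benzylidene]furan-2,4(3H,5H)-dione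
Conditions: (−)-PPY* [planar-chiral (η5-C5Me5)Fe-fused 4-pyrrolidinopyridine, 10 mol %], 4 Å MS, toluene, −40 °C; 20 (1.3 equiv in toluene) by syringe pump over 8 h, then to −20 °C
Reagents that add atoms: none
Why: Proposed new method: the chiral pyridine adds to the carbonyl carbon of 20 to give a zwitterionic acylpyridinium enolate whose fully substituted α-carbon attacks acyl carbon C4 of 11, the tetrahedral intermediate breaks the C4–O3 bond, the hemiketal alkoxide sheds acetone irreversibly, and the oxygen now on C5 attacks the acylpyridinium carbon in a 5-exo-trig O-acylation that forms O1–C2, closes the furan-2,4-dione and frees the catalyst (the reverse order, in which the catalyst opens 11, the C5 enolate oxygen adds to the ketene and the resulting ester enolate is C-acylated 5-exo-trig by the tethered acylpyridinium, ends at the same product). The closest known reaction types are the pulvinone annulation of lithium arylacetate enolates with 5-arylidene-dioxolanones (Claisen acylation, acetone loss, lactonisation) and the chiral 4-aminopyridine catalysis of aryl(alkyl)ketene additions and of Steglich-type O-to-C acyl shifts that create quaternary carbons. The only new stereocentre, C3, arises in the C3–C4 bond formation and is controlled by the planar-chiral catalyst, which sits next to the prochiral enolate carbon and screens one of its faces, while the size difference between the flat aryl group and the prenyl CH2 fixes the enolate geometry; both enantiomers of 19 converge because 20 is planar. The step needs C- rather than O-acylation and 1,2- rather than 1,4-attack, which the doubly oxygen-activated acyl carbon of the dioxolanone and the electron-rich silyloxyaryl group (a deactivated benzylidene β-carbon) should secure, and it needs ketene dimerisation to be held back, which the slow addition secures. The Z alkene should pass through unchanged, since no proton source is present and Z is also the more stable geometry. The group expelled in the ring closure is the neutral catalyst and not an alkoxide, so nothing in the flask can reopen the non-enolisable β-keto enol lactone by retro-Claisen cleavage.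

**Step 15**
Reactants: 21 (3S,5Z)-3-prenyl-3-[3-prenyl-4-(triisopropylsilyloxy)phenyl]-5-[3-prenyl-4-(triisopropylsilyloxy)benzylidene]furan-2,4(3H,5H)-dione
Product: 22 (3S,5Z)-3-(4-hydroxy-3-prenylphenyl)-5-(4-hydroxy-3-prenylbenzylidene)-3-prenylfuran-2,4(3H,5H)-dione (CNP0567773.1)
Conditions: HF·pyridine (excess), pyridine, THF, 0 °C to rt, polypropylene vessel; pH 7 phosphate buffer work-up
Reagents that add atoms: none
Why: Fluoride-driven desilylation in a buffered, weakly acidic medium frees both phenols without a basic nucleophile that could open the enol lactone and without strong acid that could cyclise the ortho-prenylphenols to chromans, and C3 bears no hydrogen and so cannot epimerise.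

**Compound list**
1 | 3-bromo-4-hydroxybenzaldehyde | O=Cc1ccc(O)c(Br)c1 | starting material
2 | 3-bromo-4-(triisopropylsilyloxy)benzaldehyde | O=Cc1ccc(O[Si](C(C)C)(C(C)C)C(C)C)c(Br)c1 | intermediate
3 | 3-bromo-4-(triisopropylsilyloxy)benzaldehyde dimethyl acetal | COC(OC)c1ccc(O[Si](C(C)C)(C(C)C)C(C)C)c(Br)c1 | intermediate
4 | prenylboronic acid pinacol ester | CC(C)=CCB1OC(C)(C)C(C)(C)O1 | starting material
5 | 3-prenyl-4-(triisopropylsilyloxy)benzaldehyde dimethyl acetal | COC(OC)c1ccc(O[Si](C(C)C)(C(C)C)C(C)C)c(CC=C(C)C)c1 | intermediate
6 | 3-prenyl-4-(triisopropylsilyloxy)benzaldehyde | CC(C)=CCc1cc(C=O)ccc1O[Si](C(C)C)(C(C)C)C(C)C | intermediate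
7 | 2,2-dimethyl-1,3-dioxolan-4-one | CC1(C)OCC(=O)O1 | starting material
8 | (±)-5-bromo-2,2-dimethyl-1,3-dioxolan-4-one | CC1(C)OC(Br)C(=O)O1 | intermediate
9 | (±)-(2,2-dimethyl-5-oxo-1,3-dioxolan-4-yl)triphenylphosphonium bromide | CC1(C)OC(=O)C([P+](c2ccccc2)(c2ccccc2)c2ccccc2)O1.[Br-] | intermediate
10 | 2,2-dimethyl-5-(triphenylphosphoranylidene)-1,3-dioxolan-4-one | CC1(C)OC(=O)C(=P(c2ccccc2)(c2ccccc2)c2ccccc2)O1 | intermediate
11 | (Z)-2,2-dimethyl-5-[3-prenyl-4-(triisopropylsilyloxy)benzylidene]-1,3-dioxolan-4-one | CC(C)=CCc1cc(/C=C2\OC(C)(C)OC2=O)ccc1O[Si](C(C)C)(C(C)C)C(C)C | intermediate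
12 | methyl 2-(3-bromo-4-hydroxyphenyl)acetate | COC(=O)Cc1ccc(O)c(Br)c1 | starting material
13 | methyl 2-[3-bromo-4-(triisopropylsilyloxy)phenyl]acetate | COC(=O)Cc1ccc(O[Si](C(C)C)(C(C)C)C(C)C)c(Br)c1 | intermediate
14 | methyl 2-[3-prenyl-4-(triisopropylsilyloxy)phenyl]acetate | COC(=O)Cc1ccc(O[Si](C(C)C)(C(C)C)C(C)C)c(CC=C(C)C)c1 | intermediate
15 | prenyl bromide | CC(C)=CCBr | starting material
16 | lithium enolate of 14 | [Li+].COC([O-])=Cc1ccc(O[Si](C(C)C)(C(C)C)C(C)C)c(CC=C(C)C)c1 | intermediate
17 | methyl (±)-5-methyl-2-[3-prenyl-4-(triisopropylsilyloxy)phenyl]hex-4-enoate | COC(=O)C(CC=C(C)C)c1ccc(O[Si](C(C)C)(C(C)C)C(C)C)c(CC=C(C)C)c1 | intermediate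
18 | (±)-5-methyl-2-[3-prenyl-4-(triisopropylsilyloxy)phenyl]hex-4-enoic acid | CC(C)=CCC(C(=O)O)c1ccc(O[Si](C(C)C)(C(C)C)C(C)C)c(CC=C(C)C)c1 | intermediate
19 | (±)-5-methyl-2-[3-prenyl-4-(triisopropylsilyloxy)phenyl]hex-4-enoyl chloride | CC(C)=CCC(C(=O)Cl)c1ccc(O[Si](C(C)C)(C(C)C)C(C)C)c(CC=C(C)C)c1 | intermediate
20 | prenyl[3-prenyl-4-(triisopropylsilyloxy)phenyl]ketene | CC(C)=CCC(=C=O)c1ccc(O[Si](C(C)C)(C(C)C)C(C)C)c(CC=C(C)C)c1 | intermediate
21 | (3S,5Z)-bis-TIPS ether of the target | CC(C)=CCc1cc(/C=C2\OC(=O)[C@@](CC=C(C)C)(c3ccc(O[Si](C(C)C)(C(C)C)C(C)C)c(CC=C(C)C)c3)C2=O)ccc1O[Si](C(C)C)(C(C)C)C(C)C | intermediate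
22 | (3S,5Z)-3-(4-hydroxy-3-prenylphenyl)-5-(4-hydroxy-3-prenylbenzylidene)-3-prenylfuran-2,4(3H,5H)-dione | CC(C)=CCc1cc(/C=C2\OC(=O)[C@@](CC=C(C)C)(c3ccc(O)c(CC=C(C)C)c3)C2=O)ccc1O | target

**Total step count:** 15
**Longest linear sequence:** 8 steps (steps 8 to 15, from 12)

**Steps most likely to fail**

1. **Step 14.**
   - **Risk:** The catalyst-bound enolate may be too weak a nucleophile for the dioxolanone acyl carbon, so that ketene dimerisation takes over. Facial selectivity at C3 may also be poor.
   - **Start:** The fallback sets out from 14 and 11 and uses known chemistry. Lithium enolate 16 (from 14 with LDA, a little over two equivalents, THF, −78 °C to rt) is combined with 11. Claisen acylation, loss of acetone and lactonisation should give the bis-TIPS pulvinone F1, (Z)-5-arylidene-3-aryl-4-hydroxyfuran-2(5H)-one.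
   - **Prenylation:** A Tsuji–Trost allylation of F1 follows, with tert-butyl prenyl carbonate and Pd(PPh3)4 in THF at rt. It attacks the unsubstituted terminus of the π-prenyl complex. Any O-prenyl product re-ionises under the catalysis, so the reaction should funnel to the C3-prenylated racemic furandione F2.
   - **Return:** Preparative HPLC on a chiral stationary phase separates the unwanted (R)-enantiomer F3 from the (S)-enantiomer. The fallback comes back to the route at 21.

2. **Step 9.**
   - **Risk:** Linear selectivity may erode through coupling at the γ-carbon of the allylboronate. The coupling may be slow next to the bulky silyloxy group, and the boronate may protodeboronate.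
   - **Start:** The fallback sets out from 13 and inverts the polarity of the coupling. Miyaura borylation (B2pin2, Pd(dppf)Cl2, KOAc, dioxane, 90 °C) should give the arylboronic acid pinacol ester F4.
   - **Return:** F4 is then coupled with prenyl bromide 15 as the electrophile (Pd(dppf)Cl2, K2CO3, THF/H2O, 50 °C). The aryl(π-prenyl)palladium intermediate eliminates at its unsubstituted terminus. The fallback comes back to the route at 14.

3. **Step 13.**
   - **Risk:** The ketene may dimerise or hydrolyse during filtration and concentration. Achiral amine carried over would drive a racemic background reaction in step 14.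
   - **Start:** The fallback sets out from 19 and does without a preformed ketene. Acid chloride 19 is added slowly to 11, the chiral catalyst and iPr2NEt as a non-nucleophilic proton sink, in toluene at low temperature.
   - **Return:** The catalyst is acylated by 19, and the acylpyridinium is deprotonated to the same zwitterionic enolate, which is consumed as it forms. This fallback makes no compound outside the list (F0). It comes back to the route at 21.

**Further compounds**
F1 | step 14 | bis-TIPS pulvinone, (Z)-4-hydroxy-3-[3-prenyl-4-(triisopropylsilyloxy)phenyl]-5-[3-prenyl-4-(triisopropylsilyloxy)benzylidene]furan-2(5H)-one | CC(C)=CCc1cc(/C=C2\OC(=O)C(c3ccc(O[Si](C(C)C)(C(C)C)C(C)C)c(CC=C(C)C)c3)=C2O)ccc1O[Si](C(C)C)(C(C)C)C(C)C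
F2 | step 14 | racemic furandione, (±)-(Z)-bis-TIPS ether of the target | CC(C)=CCc1cc(/C=C2\OC(=O)C(CC=C(C)C)(c3ccc(O[Si](C(C)C)(C(C)C)C(C)C)c(CC=C(C)C)c3)C2=O)ccc1O[Si](C(C)C)(C(C)C)C(C)C
F3 | step 14 | (3R,5Z)-enantiomer of 21 | CC(C)=CCc1cc(/C=C2\OC(=O)[C@](CC=C(C)C)(c3ccc(O[Si](C(C)C)(C(C)C)C(C)C)c(CC=C(C)C)c3)C2=O)ccc1O[Si](C(C)C)(C(C)C)C(C)C
F4 | step 9 | methyl 2-[3-(4,4,5,5-tetramethyl-1,3,2-dioxaborolan-2-yl)-4-(triisopropylsilyloxy)phenyl]acetate | COC(=O)Cc1ccc(O[Si](C(C)C)(C(C)C)C(C)C)c(B2OC(C)(C)C(C)(C)O2)c1
F0 | step 13 | none | none
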